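The runs were computed for substances that don't exist.

I decided to carry a single number out of the readings, before any rate constant: the target's share of the product pool, where the pool is target plus isomer of the product.

all flasks: starting material 0.017 M; enzyme 1.7 µM
- maple: second substrate 0.011 M (fed, over 1.5 h); run made earlier; the fed solution adds 1.0 times the starting volume
- elm: second substrate 0.044 M (fed, over 1.5 h); run made earlier; the fed solution adds 1.0 times the starting volume
- flask: second substrate 0.0221 M (fed, over 1.5 h); the fed solution adds 1.0 times the starting volume; time 15 d

| run | time / d | target / % | isomer of the product / % |
|---|---|---|---|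
| maple | 0.625 | 19.8 | 15.8 |
| maple | 1.04 | 17.2 | 29.6 |
| maple | 1.67 | 12.4 | 44.5 |
| maple | 2.50 | 8.4 | 52.9 |
| maple | 4.00 | 6.4 | 58.2 |
| maple | 6.00 | 5.3 | 59.1 |
| maple | 10.0 | 5.5 | 59.3 |
| elm | 0.500 | 39.6 | 23.5 |
| elm | 1.25 | 27.0 | 71.3 |
| elm | 2.50 | 9.9 | 90.2 |
| elm | 4.00 | 8.0 | 92.1 |
| elm | 5.00 | 7.9 | 91.8 |
| elm | 8.00 | 8.5 | 91.8 |
| elm | 10.0 | 8.6 | 91.4 |

(standard deviation of a reading: 0.3 percentage points)

- every charge counts on the volume at the start, and the solution that is fed holds the whole dose
- the reaction counts as stopped when no species that holds the starting material changes by six tenths of a point or more over the second half of the time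

1. the state of affairs at 15 d: stopped, and by what, or still going (all of the starting material has reacted / forward and back rates have come level / no working catalyst is left / it is still moving / the second substrate has run out first)
2. amount of target at 15 d, in percent of the starting material charged
3. amount of isomer of the product at 15 d, in percent of the starting material charged

Two extreme versions of the flask can be solved in the head. In the first, product stays as it was made and target equals the pool (kinetic control). In the second, the pool ends wholly as isomer. Elm's first reading leans towards the first, with 39.6 % target against 23.5 % isomer at 0.500 d, but its target then falls and levels off above zero, so the real flask lies between them.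

An even split, isomer over target of one, is the zero of this scale. From 4.00 d onward elm gives a share of 8.25 %, a ratio of 11.1 on the isomer side (thermodynamic control). Maple's last two readings give 8.36 %, from a smaller pool than elm's.

In maple and elm the pool follows the smaller charge. Elm's last reading sums to 100 %. Maple's last reading sums to 64.8 %, and its charges allow 64.7 %. This flask holds more second substrate than starting material, so starting material is the limiting reagent and the pool can reach 100 %. Elm read level from 4.00 d and maple from 6.00 d, which is earlier than 15 d, so I committed to a stopped flask with 8.25 % target and 91.8 % isomer.

The forecast said all of the starting material has reacted, with 8.3 % target and 91.5 % isomer, on the ground: “This is an equilibrium reached within about 4 d.”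

The flask gives all of the starting material has reacted, with 8.33 % target and 91.7 % isomer.

    ternary complex → enzyme + target (k = 0.250 s⁻¹)
    starting material + enzyme ⇌ starting complex (K = 77.0 M⁻¹, k = 750 M⁻¹ s⁻¹)
    target ⇌ isomer of the product (K = 11.0, k = 2.30 × 10⁻⁵ s⁻¹)
    second substrate + starting complex ⇌ ternary complex (K = 1500 M⁻¹, k = 89.0 M⁻¹ s⁻¹)

The flask's share comes to 8.33 %. The gap between its target and its pool comes from the loss of target to isomer, both ways: the run without that step holds >99.9 % target instead of 8.33 %. A neighbour charged with 0.029 M of starting material has 0.762 equiv of second substrate, and 0 % of that is left at 15.0 d. Share times pool there gives 6.29 % target, and the neighbour shows 6.35 %.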